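The earlier runs and the new flask were generated by integration on assumed constants, and the scatter is random.

4 questions stand on one flask, epsilon, which has already been followed for a while: when its target peaks, how high, and from when until when it stays close to that peak.

in all of them: substrate 20 mM

|  | partner | second reagent | third reagent | remark | time |
|---|---|---|---|---|---|
| epsilon | 2.5 equiv | 2 equiv | 1.1 equiv | the very flask that is asked about, followed so far |  |
| theta | 2.5 equiv | 2 equiv | 0.74 equiv | run made earlier |  |
| flask | 2.50 equiv | 2.00 equiv | 1.10 equiv |  | 8.0 d |

| run | time / d | target / % | substrate / % |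
|---|---|---|---|
| epsilon | 0.625 | 18.5 | 38.7 |
| epsilon | 1.04 | 32.6 | 21.9 |
| epsilon | 2.00 | 46.1 | 8.2 |
| epsilon | 4.00 | 40.4 | 0.5 |
| theta | 0.625 | 14.7 | 38.8 |
| theta | 1.25 | 30.1 | 15.8 |
| theta | 2.50 | 36.6 | 5.1 |
| theta | 6.00 | 21.3 | 0 |

(each reading ± 1 percentage point)

1. time, not beyond 8.0 d, at which the flask holds most target
2. the amount of target, in percent of the substrate charged, at that time
3. earliest time at which at least nineteen twentieths of that best amount are there, in d
4. latest time at which they still are, in d

Take time first. The substrate can use up one equivalent of the 2.5 equiv of partner charged, so we roughly freeze [partner] and treat the substrate as pseudo-first-order. Epsilon's substrate falls from the charge to 8.2% at 2.00 d, which reads as 1.25 d⁻¹. This is the substrate clock: the natural log of charged over remaining substrate, divided by the time. Theta's target later falls from 36.6% to 21.3% between 2.50 d and 6.00 d, a loss of 0.155 d⁻¹. Epsilon's clock is thus faster than theta's loss, and we expect the peak late in the substrate's decay. Theta's highest reading came with 5.1% of substrate left, and epsilon's clock reaches that remainder at 2.38 d, which is our own reckoning of the peak time.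

Next, the third reagent. By hand, it should leave the clock alone, since the substrate step does not contain it. The readings at 0.625 d agree: substrate stands at 38.7% in epsilon and 38.8% in theta. With 1.49-fold third reagent, epsilon's target reads 1.26-fold theta's there, less than in proportion.

Last, the substrate charge, which epsilon and theta share. By hand, with equivalents held, the clock follows [partner] and so scales with the charge.

The forecast expects 46.8% at 2.4 d, with the window from 1.7 d to 3.2 d, and for the peak it gives as its ground “Balancing formation against leakage”.

The flask gives 46.4% at 2.42 d, and the window runs from 1.75 d to 3.33 d. By 8.00 d the target is down to 22.1%, with side product at 75.5%, so the flask is worth stopping inside the window. At 2.42 d the clock gives 4.86% of substrate, and the flask holds 4.53%.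

    intermediate B → side product (k = 0.00120 min⁻¹)
    second reagent + intermediate A → intermediate B (k = 0.0380 L mol⁻¹ min⁻¹)
    third reagent + intermediate B ⇌ target (K = 450 L mol⁻¹, k = 0.310 L mol⁻¹ min⁻¹)
    substrate + partner → intermediate A (k = 0.0250 L mol⁻¹ min⁻¹)

For a neighbour flask with 8.0 mM of substrate, equivalents and time held, our scaling reckons a clock of 0.500 d⁻¹, hence 1.83% of substrate at 8.0 d. It holds 1.92% then, and its target reaches 22.4%.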